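## Retrosynthetic overview

1. Target 19 ⇐ diol 18 (acetylation) ⇐ keto enoate 17 (hydride reduction, C7 set by the ring) ⇐ methyl ketone 15 (Horner–Wadsworth–Emmons, C13=C14).
2. 15 ⇐ bicyclic enone 11 + ketal Grignard from 12: 1,2-addition makes C9–C11, then a Dauben–Babler oxidative 1,3-transposition moves oxygen to C7 and the alkene to C8=C9.
3. 11 ⇐ hydrazone 8: ring A is closed through the C3–C4 bond by a visible-light cobalt-hydride radical cyclization onto a traceless sulfonylhydrazone acceptor (key step).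
4. 8 ⇐ (S)-carvone 1: α′-methylation, then α′-alkylation anti to the isopropenyl group sets C10; C5 is bought with 1.
5. Ring order: ring B (from carvone) first, ring A second, side chain last.

Assumption: labdane numbering (C1–C20) is used for positions; 4, 12 and 16 are taken as catalogue chemicals.

## Route

Step 1
Reactants: 1 (S)-(+)-carvone
Product: 3 (5S)-2,6-dimethyl-5-(prop-1-en-2-yl)cyclohex-2-en-1-one (6-methylcarvone; C6 epimers), via lithium dienolate 2 (not isolated)
Conditions: LiN(i-Pr)2 (1.1 equiv), THF, −78 °C; MeI, −78 → 0 °C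
Reagents that add atoms: iodomethane (SMILES: CI)
Why: Kinetic α′-deprotonation gives the cross-conjugated dienolate, which is C-methylated (enolate alkylation); the new C6 centre is flattened again in step 2, so its epimer ratio does not matter.

Step 2
Reactants: 3 6-methylcarvone; 4 2-(2-iodoethyl)-1,3-dioxolane
Product: 6 (5R,6R)-6-[2-(1,3-dioxolan-2-yl)ethyl]-2,6-dimethyl-5-(prop-1-en-2-yl)cyclohex-2-en-1-one, via lithium enolate 5 (not isolated)
Conditions: LiN(i-Pr)2 (1.1 equiv), THF, −78 °C; 4 (1.5 equiv), DMPU, −78 → 0 °C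
Reagents that add atoms: none
Why: Enolate alkylation in which the iodide approaches the tetrasubstituted enolate anti to the adjacent isopropenyl group, placing the three-carbon chain trans to it (methyl cis) and so setting quaternary C10 under control of the carvone stereocentre (dr expected about 10:1, as for the analogous allylation).

Step 3
Reactants: 6 dioxolane ketone
Product: 8 (E)-N-tosylhydrazone of 3-[(1R,6R)-1,3-dimethyl-2-oxo-6-(prop-1-en-2-yl)cyclohex-3-en-1-yl]propanal, via keto aldehyde 7 (not isolated)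
Conditions: 1 M aq. HCl, THF, 25 °C; then TsNHNH2 (1.05 equiv), MeOH, 25 °C
Reagents that add atoms: 4-methylbenzenesulfonohydrazide (SMILES: Cc1ccc(cc1)S(=O)(=O)NN)
Why: Acetal hydrolysis followed by hydrazone condensation at the unhindered aldehyde; the hindered conjugated ring ketone does not compete at 25 °C.

Step 4
Reactants: 8 tosylhydrazone
Product: 11 (4aR,8aR)-2,5,5,8a-tetramethyl-4a,5,6,7,8,8a-hexahydronaphthalen-1(4H)-one, via cyclized sulfonylhydrazide 9 (not isolated), via monoalkyl diazene 10 (not isolated)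
Conditions: Co(salen′) 5 mol % (salen′ = N,N′-bis(3,5-di-tert-butylsalicylidene)ethane-1,2-diamine dianion, achiral, divalent cobalt), [Ir(ppy)2(dtbbpy)]PF6 1 mol %, Hantzsch ester (diethyl 2,6-dimethyl-1,4-dihydropyridine-3,5-dicarboxylate, 1.5 equiv), 2,4,6-collidinium triflate 20 mol %, degassed MeCN/EtOH, 450 nm LEDs, 25 °C; then 70 °C, dark
Reagents that add atoms: none
Why: Proposed new method: a visible-light cobalt-hydride MHAT cyclization onto a tethered aldehyde N-tosylhydrazone used as a traceless radical acceptor — the photoreduced iridium complex reduces divalent cobalt to monovalent cobalt, protonation gives a cobalt hydride that delivers H• to the terminal CH2 of the 1,1-disubstituted alkene (Markovnikov), the tertiary C4 radical adds 6-exo-trig to the hydrazone carbon (C3) and so forges the C3–C4 bond, quaternary C4 and ring A, the hydrazinyl radical is reduced by the Hantzsch ester to 9, and warming expels sulfinate and then N2 (via 10) to leave CH2; no stereocentre is created and C5/C10 are untouched, so the trans ring fusion follows from step 2; the closest known reaction types are iron-hydride MHAT hydromethylation of alkenes with formaldehyde sulfonylhydrazones, thermal MHAT radical cyclizations onto hydrazones and ketones, and the Caglioti-type collapse of N-alkyl-N′-sulfonylhydrazides.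

Step 5
Reactants: 11 bicyclic enone; 12 2-(2-bromoethyl)-2-methyl-1,3-dioxolane
Product: 13 (4aR,8aR)-2,5,5,8a-tetramethyl-1-[2-(2-methyl-1,3-dioxolan-2-yl)ethyl]-1,4,4a,5,6,7,8,8a-octahydronaphthalen-1-ol (C9 carbinol; configuration inconsequential)
Conditions: 12, Mg, THF, 30 °C; anhydrous CeCl3, THF, −78 °C; then 11, −78 → 0 °C; aq. NH4Cl
Reagents that add atoms: none
Why: Organocerium 1,2-addition (Imamoto conditions) to the hindered, enolizable enone carbonyl forms the C9–C11 bond; attack anti to the axial angular methyl is expected, but the C9 configuration is erased in step 6.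

Step 6
Reactants: 13 tertiary allylic alcohol
Product: 15 (4aR,8aR)-3,4a,8,8-tetramethyl-4-(3-oxobutyl)-4a,5,6,7,8,8a-hexahydronaphthalen-2(1H)-one, via dioxolane enone 14 (not isolated)
Conditions: [C5H5NH][CrO3Cl] (3 equiv), 4 Å MS, CH2Cl2, 25 °C; filter; then 1 M aq. HCl, THF, 25 °C
Reagents that add atoms: pyridinium chlorochromate (SMILES: [O-][Cr](=O)(=O)Cl.c1cc[nH+]cc1); water (SMILES: O)
Why: Dauben–Babler oxidative 1,3-transposition, in which the tertiary allylic chromate ester undergoes a [3,3] shift to C7 and is oxidized there, giving the C7 ketone and the tetrasubstituted C8=C9 alkene that carries the side chain; dilute acid then unmasks the methyl ketone.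

Step 7
Reactants: 15 diketone; 16 ethyl 2-(diisopropoxyphosphoryl)acetate
Product: 17 ethyl (2E)-3-methyl-5-[(4aR,8aR)-2,5,5,8a-tetramethyl-3-oxo-3,4,4a,5,6,7,8,8a-octahydronaphthalen-1-yl]pent-2-enoate
Conditions: 16 (1.5 equiv), NaH, THF, 0 °C; then 15, 0 → 25 °C
Reagents that add atoms: none
Why: Horner–Wadsworth–Emmons olefination of the unhindered methyl ketone (the hindered, vinylogous C7 ketone is inert); the bulky diisopropyl phosphonate should give about 9:1 E:Z, and the minor Z ester is removed by chromatography.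

Step 8
Reactants: 17 keto enoate
Product: 18 (2R,4aR,8aR)-4-[(3E)-5-hydroxy-3-methylpent-3-en-1-yl]-3,4a,8,8-tetramethyl-1,2,4a,5,6,7,8,8a-octahydronaphthalen-2-ol
Conditions: i-Bu2AlH (4.5 equiv), CH2Cl2, −78 °C; aq. KNaC4H4O6 work-up
Reagents that add atoms: none
Why: 1,2-Reduction of both the enoate and the enone; hydride adds axially to C7 from the face opposite the angular C10 methyl, giving the pseudo-equatorial 7-OH cis to that methyl (7R), the same substrate control that turns carvone into cis-carveol.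

Step 9
Reactants: 18 diol
Product: 19 (2E)-5-[(3R,4aR,8aR)-3-(acetyloxy)-2,5,5,8a-tetramethyl-3,4,4a,5,6,7,8,8a-octahydronaphthalen-1-yl]-3-methylpent-2-en-1-yl acetate (target)
Conditions: Ac2O, pyridine, DMAP (cat.), CH2Cl2, 0 → 25 °C
Reagents that add atoms: acetic anhydride (SMILES: CC(=O)OC(C)=O)
Why: Nucleophile-catalysed acylation of the primary and the secondary allylic alcohol with retention at C7 gives the diacetate.

## Compound list

1 | (S)-(+)-carvone, (5S)-2-methyl-5-(prop-1-en-2-yl)cyclohex-2-en-1-one | O=C1C(C)=CC[C@H](C(C)=C)C1 | starting material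
2 | lithium cross-conjugated dienolate of 1 | [Li]OC1=C[C@@H](C(C)=C)CC=C1C | intermediate (not isolated)
3 | (5S)-2,6-dimethyl-5-(prop-1-en-2-yl)cyclohex-2-en-1-one (C6 epimers) | O=C1C(C)=CC[C@H](C(C)=C)C1C | intermediate
4 | 2-(2-iodoethyl)-1,3-dioxolane | ICCC1OCCO1 | starting material
5 | lithium enolate of 3 | [Li]OC1=C(C)[C@@H](C(C)=C)CC=C1C | intermediate (not isolated)
6 | (5R,6R)-6-[2-(1,3-dioxolan-2-yl)ethyl]-2,6-dimethyl-5-(prop-1-en-2-yl)cyclohex-2-en-1-one | O=C1C(C)=CC[C@H](C(C)=C)[C@@]1(C)CCC2OCCO2 | intermediate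
7 | 3-[(1R,6R)-1,3-dimethyl-2-oxo-6-(prop-1-en-2-yl)cyclohex-3-en-1-yl]propanal | O=C1C(C)=CC[C@H](C(C)=C)[C@@]1(C)CCC=O | intermediate (not isolated)
8 | N′-[(1E)-3-[(1R,6R)-1,3-dimethyl-2-oxo-6-(prop-1-en-2-yl)cyclohex-3-en-1-yl]propylidene]-4-methylbenzenesulfonohydrazide | O=C1C(C)=CC[C@H](C(C)=C)[C@@]1(C)CC/C=N/NS(=O)(=O)c2ccc(C)cc2 | intermediate
9 | 4-methyl-N′-[(4aR,8aR)-1,1,4a,6-tetramethyl-5-oxo-1,2,3,4,4a,5,8,8a-octahydronaphthalen-2-yl]benzenesulfonohydrazide (C3 epimers, labdane numbering) | O=C1C(C)=CC[C@@H]2C(C)(C)C(NNS(=O)(=O)c3ccc(C)cc3)CC[C@@]12C | intermediate (not isolated)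
10 | (4aR,8aR)-6-diazenyl-2,5,5,8a-tetramethyl-4a,5,6,7,8,8a-hexahydronaphthalen-1(4H)-one | O=C1C(C)=CC[C@@H]2C(C)(C)C(N=N)CC[C@@]12C | intermediate (not isolated)
11 | (4aR,8aR)-2,5,5,8a-tetramethyl-4a,5,6,7,8,8a-hexahydronaphthalen-1(4H)-one | O=C1C(C)=CC[C@@H]2C(C)(C)CCC[C@@]12C | intermediate
12 | 2-(2-bromoethyl)-2-methyl-1,3-dioxolane | CC1(CCBr)OCCO1 | starting material
13 | (4aR,8aR)-2,5,5,8a-tetramethyl-1-[2-(2-methyl-1,3-dioxolan-2-yl)ethyl]-1,4,4a,5,6,7,8,8a-octahydronaphthalen-1-ol (carbinol centre unassigned) | OC1(CCC3(C)OCCO3)C(C)=CC[C@@H]2C(C)(C)CCC[C@@]12C | intermediate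
14 | (4aR,8aR)-3,4a,8,8-tetramethyl-4-[2-(2-methyl-1,3-dioxolan-2-yl)ethyl]-4a,5,6,7,8,8a-hexahydronaphthalen-2(1H)-one | CC1(CCC2=C(C)C(=O)C[C@@H]3C(C)(C)CCC[C@@]23C)OCCO1 | intermediate (not isolated)
15 | (4aR,8aR)-3,4a,8,8-tetramethyl-4-(3-oxobutyl)-4a,5,6,7,8,8a-hexahydronaphthalen-2(1H)-one | CC(=O)CCC1=C(C)C(=O)C[C@@H]2C(C)(C)CCC[C@@]12C | intermediate
16 | ethyl 2-(diisopropoxyphosphoryl)acetate | CCOC(=O)CP(=O)(OC(C)C)OC(C)C | starting material
17 | ethyl (2E)-3-methyl-5-[(4aR,8aR)-2,5,5,8a-tetramethyl-3-oxo-3,4,4a,5,6,7,8,8a-octahydronaphthalen-1-yl]pent-2-enoate | CCOC(=O)/C=C(\C)CCC1=C(C)C(=O)C[C@@H]2C(C)(C)CCC[C@@]12C | intermediate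
18 | (2R,4aR,8aR)-4-[(3E)-5-hydroxy-3-methylpent-3-en-1-yl]-3,4a,8,8-tetramethyl-1,2,4a,5,6,7,8,8a-octahydronaphthalen-2-ol | OC/C=C(\C)CCC1=C(C)[C@H](O)C[C@@H]2C(C)(C)CCC[C@@]12C | intermediate
19 | (2E)-5-[(3R,4aR,8aR)-3-(acetyloxy)-2,5,5,8a-tetramethyl-3,4,4a,5,6,7,8,8a-octahydronaphthalen-1-yl]-3-methylpent-2-en-1-yl acetate | CC(=O)OC/C=C(\C)CCC1=C(C)[C@H](OC(C)=O)C[C@@H]2C(C)(C)CCC[C@@]12C | target

## Step count and risk assessment

Total step count: 9. Longest linear sequence: 9 steps (1 → 19).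

**Step 2 (alkylation of a hindered tetrasubstituted enolate with an unactivated primary iodide).** The iodide may eliminate or react too slowly. The fallback sets out from 3 and uses the much more reactive allyl bromide (LiN(i-Pr)2, THF, −78 → 0 °C), which gives, again anti to the isopropenyl group, (5R,6R)-2,6-dimethyl-6-(prop-2-en-1-yl)-5-(prop-1-en-2-yl)cyclohex-2-en-1-one F1. Chemoselective anti-Markovnikov hydroboration of the monosubstituted alkene with [(CH3)2CHCH(CH3)]2BH (THF, 0 °C) and oxidation with NaBO3·4H2O gives (5R,6R)-6-(3-hydroxypropyl)-2,6-dimethyl-5-(prop-1-en-2-yl)cyclohex-2-en-1-one F2. Dess–Martin oxidation then returns to the route at aldehyde 7, which is condensed with tosylhydrazide as in step 3.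

**Step 4 (the proposed photochemical ring closure).** Possible failures are reversible MHAT with alkene isomerization, simple hydrogenation of the isopropenyl group, or direct reduction of the hydrazone. The fallback uses known chemistry and sets out from 3.
- Alkylation with methyl 2-(bromomethyl)acrylate (LiN(i-Pr)2, THF, −78 °C) gives methyl 2-{[(1R,6R)-1,3-dimethyl-2-oxo-6-(prop-1-en-2-yl)cyclohex-3-en-1-yl]methyl}prop-2-enoate F3.
- Thermal iron-hydride MHAT Giese cyclization (Fe(acac)3, trivalent iron, PhSiH3, EtOH/ethylene glycol, 60 °C) has the tertiary C4 radical add to the terminal acrylate carbon (6-endo), giving methyl (4aR,8aR)-4,4,7,8a-tetramethyl-8-oxo-1,2,3,4,4a,5,8,8a-octahydronaphthalene-2-carboxylate F4 (C2 epimers).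
- Saponification (LiOH, THF/H2O) gives the corresponding carboxylic acid F5.
- Acridinium-photocatalysed hydrodecarboxylation (9-mesityl-10-methylacridinium tetrafluoroborate, PhSSPh, i-Pr2NEt, CF3CH2OH, 450 nm) removes the carboxyl group and comes back to the route at 11.

**Step 7 (geometry of the C13=C14 alkene).** Olefination of a methyl ketone may give too much Z isomer. The fallback builds the alkene by stereospecific syn-carbometalation and sets out from 11.
- Addition of [4-(trimethylsilyl)but-3-yn-1-yl]magnesium bromide (from commercial 4-bromo-1-(trimethylsilyl)but-1-yne and Mg) with CeCl3 gives (4aR,8aR)-2,5,5,8a-tetramethyl-1-[4-(trimethylsilyl)but-3-yn-1-yl]-1,4,4a,5,6,7,8,8a-octahydronaphthalen-1-ol F6.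
- Oxidative transposition with [C5H5NH][CrO3Cl] gives (4aR,8aR)-3,4a,8,8-tetramethyl-4-[4-(trimethylsilyl)but-3-yn-1-yl]-4a,5,6,7,8,8a-hexahydronaphthalen-2(1H)-one F7.
- Luche reduction (NaBH4, CeCl3, MeOH, −78 °C) gives (2R,4aR,8aR)-3,4a,8,8-tetramethyl-4-[4-(trimethylsilyl)but-3-yn-1-yl]-1,2,4a,5,6,7,8,8a-octahydronaphthalen-2-ol F8, which is desilylated in the same flask (K2CO3, MeOH) to (2R,4aR,8aR)-4-(but-3-yn-1-yl)-3,4a,8,8-tetramethyl-1,2,4a,5,6,7,8,8a-octahydronaphthalen-2-ol F9.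
- Negishi methylalumination (AlMe3, Cp2ZrCl2 cat., CH2Cl2), then n-BuLi and paraformaldehyde, gives only the E allylic alcohol and comes back to the route at diol 18.

## Further compounds

F1 | step 2 | (5R,6R)-2,6-dimethyl-6-(prop-2-en-1-yl)-5-(prop-1-en-2-yl)cyclohex-2-en-1-one | O=C1C(C)=CC[C@H](C(C)=C)[C@@]1(C)CC=C
F2 | step 2 | (5R,6R)-6-(3-hydroxypropyl)-2,6-dimethyl-5-(prop-1-en-2-yl)cyclohex-2-en-1-one | O=C1C(C)=CC[C@H](C(C)=C)[C@@]1(C)CCCO
F3 | step 4 | methyl 2-{[(1R,6R)-1,3-dimethyl-2-oxo-6-(prop-1-en-2-yl)cyclohex-3-en-1-yl]methyl}prop-2-enoate | O=C1C(C)=CC[C@H](C(C)=C)[C@@]1(C)CC(=C)C(=O)OC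
F4 | step 4 | methyl (4aR,8aR)-4,4,7,8a-tetramethyl-8-oxo-1,2,3,4,4a,5,8,8a-octahydronaphthalene-2-carboxylate (C2 epimers) | O=C1C(C)=CC[C@@H]2C(C)(C)CC(C(=O)OC)C[C@@]12C
F5 | step 4 | (4aR,8aR)-4,4,7,8a-tetramethyl-8-oxo-1,2,3,4,4a,5,8,8a-octahydronaphthalene-2-carboxylic acid (C2 epimers) | O=C1C(C)=CC[C@@H]2C(C)(C)CC(C(=O)O)C[C@@]12C
F6 | step 7 | (4aR,8aR)-2,5,5,8a-tetramethyl-1-[4-(trimethylsilyl)but-3-yn-1-yl]-1,4,4a,5,6,7,8,8a-octahydronaphthalen-1-ol | OC1(CCC#C[Si](C)(C)C)C(C)=CC[C@@H]2C(C)(C)CCC[C@@]12C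
F7 | step 7 | (4aR,8aR)-3,4a,8,8-tetramethyl-4-[4-(trimethylsilyl)but-3-yn-1-yl]-4a,5,6,7,8,8a-hexahydronaphthalen-2(1H)-one | C[Si](C)(C)C#CCCC1=C(C)C(=O)C[C@@H]2C(C)(C)CCC[C@@]12C
F8 | step 7 | (2R,4aR,8aR)-3,4a,8,8-tetramethyl-4-[4-(trimethylsilyl)but-3-yn-1-yl]-1,2,4a,5,6,7,8,8a-octahydronaphthalen-2-ol | C[Si](C)(C)C#CCCC1=C(C)[C@H](O)C[C@@H]2C(C)(C)CCC[C@@]12C
F9 | step 7 | (2R,4aR,8aR)-4-(but-3-yn-1-yl)-3,4a,8,8-tetramethyl-1,2,4a,5,6,7,8,8a-octahydronaphthalen-2-ol | C#CCCC1=C(C)[C@H](O)C[C@@H]2C(C)(C)CCC[C@@]12C
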